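Cuts: the four phenol protecting groups come off last. The C3–O bond is traced back to a C3–B bond. Ring C is then cut at C3–C4 and O1–C2, and the ring B half at C1'–vinyl and at aryl–CH2(geranyl).
Enabling feature: O1, C8a, C4a and C4 of ring C form the oxadiene of an ortho-quinone methide of ring A. C2=C3 is the side-chain alkene of a ring B styrene, and the C3 hydroxyl sits on a carbon that can carry boron through the cycloaddition.
Forward order: rings A and B are bought as arenes. Ring B is geranylated at the bromine next to oxygen and then joined to vinyl MIDA boronate, while ring A is taken to the salicyl alcohol. Ring C is the only ring made, and it closes when the two halves meet.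
Stereochemistry: the 2,3-trans relation comes from suprafacial addition to the E alkene, and the absolute configuration from a chiral phosphoric acid. C–B becomes C–O with retention, and the E geranyl alkene comes from geranyl bromide.
Key step: step 7

Assumption: the sense of induction of the chiral acid in step 7, and of the chiral ligand in its fallback, cannot be deduced from related reactions. Both antipodes of the acid are commercial, and the one that leads to the 2R,3S series of the target is meant.

Step 1
Reactants: 1 3,5-dibromosalicylaldehyde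
Product: 3 3,5-dibromocatechol, via aryl formate 2 (not isolated)
Conditions: 30% H2O2, aq NaOH, 0 °C to rt; then HCl
Reagents that add atoms: hydrogen peroxide, OO
Why: Dakin oxidation, in which hydroperoxide adds to the formyl group of the ortho-hydroxy arene, the aryl group migrates to oxygen and the formate 2 is saponified in the same basic medium, both C–Br bonds being inert.

Step 2
Reactants: 3 3,5-dibromocatechol
Product: 4 1,5-dibromo-2,3-bis(methoxymethoxy)benzene
Conditions: MOMCl, i-Pr2NEt, CH2Cl2, 0 °C to rt
Reagents that add atoms: chloromethyl methyl ether (MOMCl), COCCl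
Why: Williamson-type O-alkylation of both phenols with the reactive α-chloro ether should give acetals that withstand organolithium reagents, palladium catalysis and basic peroxide.

Step 3
Reactants: 4 1,5-dibromo-2,3-bis(methoxymethoxy)benzene; 5 geranyl bromide
Product: 8 5-bromo-1-[(2E)-3,7-dimethylocta-2,6-dienyl]-2,3-bis(methoxymethoxy)benzene, via aryllithium 6 (not isolated), via arylcopper 7 (not isolated)
Conditions: n-BuLi (1.0 equiv), THF, −78 °C; CuBr·SMe2, −78 to −40 °C; 5, −40 to 0 °C
Reagents that add atoms: n-butyllithium, [Li]CCCC (the lithium of 6 only); CuBr·SMe2, CSC.[Cu]Br (the copper of 7 only)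
Why: Bromine–lithium exchange goes to the bromine flanked by the chelating OMOM group, as is known for 2,4-dibromoanisoles, and the derived arylcopper displaces the primary allylic bromide in the SN2 sense with the E geometry kept, while the remaining C–Br bond is untouched by aryl copper species at this temperature.

Step 4
Reactants: 8 5-bromo-1-geranyl-2,3-bis(methoxymethoxy)benzene; 9 vinyl MIDA boronate
Product: 10 (E)-2-[3-geranyl-4,5-bis(methoxymethoxy)phenyl]vinyl MIDA boronate
Conditions: Pd2(dba)3 (2.5 mol %), [HP(t-Bu)3]BF4 (10 mol %), Cy2NMe, anhydrous dioxane, 60 °C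
Reagents that add atoms: none
Why: Mizoroki–Heck arylation, a documented reaction of vinyl MIDA boronate: the saturated boron cannot transmetalate without water, insertion places the aryl group on the unsubstituted carbon, and syn β-hydride elimination gives the E alkene.

Step 5
Reactants: 11 2,4,6-trihydroxybenzaldehyde
Product: 12 2-hydroxy-4,6-bis(methoxymethoxy)benzaldehyde
Conditions: MOMCl (2.1 equiv), i-Pr2NEt (2.5 equiv), CH2Cl2, 0 °C to rt
Reagents that add atoms: chloromethyl methyl ether (MOMCl), COCCl
Why: Selective O-alkylation, standard for 2,4,6-trihydroxyaryl carbonyl compounds, because after two alkylations the last ortho hydroxyl is held in a hydrogen bond to the formyl oxygen and stays free.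

Step 6
Reactants: 12 2-hydroxy-4,6-bis(methoxymethoxy)benzaldehyde
Product: 13 2-(hydroxymethyl)-3,5-bis(methoxymethoxy)phenol
Conditions: NaBH4, THF/MeOH, 0 °C, 20 min; pH 7 buffer; used directly
Reagents that add atoms: none
Why: Borohydride 1,2-reduction of an aryl aldehyde, run cold and briefly and worked up at neutral pH so that the electron-rich salicyl alcohol neither ionises nor is reduced further.

Step 7
Reactants: 13 2-(hydroxymethyl)-3,5-bis(methoxymethoxy)phenol; 10 (E)-2-[3-geranyl-4,5-bis(methoxymethoxy)phenyl]vinyl MIDA boronate
Product: 15 (2S,3S)-2-[3-geranyl-4,5-bis(methoxymethoxy)phenyl]-5,7-bis(methoxymethoxy)chroman-3-yl MIDA boronate (2,3-trans), via ortho-quinone methide 14 (not isolated)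
Conditions: TRIP [3,3'-bis(2,4,6-triisopropylphenyl)-1,1'-binaphthyl-2,2'-diyl hydrogen phosphate] (10 mol %) as the single enantiomer that leads to (2S,3S)-15, 5 Å MS, CH2Cl2, 0 °C; 13 (2 equiv) added to 10 over 12 h
Reagents that add atoms: none
Why: Proposed new method: the acid ionises the benzylic C–OH bond of 13, which the ring oxygens ortho and para to it make labile, and the resulting ortho-quinone methide 14 stays hydrogen-bonded through its carbonyl oxygen to the chiral phosphate while its 4π unit O1=C8a–C4a=C4 adds to the 2π bond C2=C3 of 10 in an inverse-demand hetero-Diels–Alder reaction, concerted but asynchronous, with C3–C4 formed ahead of O1–C2. The closest known reaction type is the chiral phosphoric acid or N-triflylphosphoramide catalysed [4+2] cycloaddition of ortho-quinone methides made in situ with styrenes to give 2-arylchromans, and what is new is the alkenyl MIDA boronate as 2π partner. Ring C, the only ring formed, closes as a six-membered oxacycle by this intermolecular [4+2] mode, and even in the stepwise limit the phenolic oxygen would capture the C2 cation through a half-chair that keeps the aryl and boryl groups equatorial. The regiochemistry needed (aryl on C2, boron on C3) is secured by the substrate, since the charge that develops at C2 is carried by the para oxygen O4' of ring B and by the electron-rich C3–B σ bond of tetrahedral boron, while the closed MIDA cage offers no vacant orbital to the phenoxide oxygen and so shuts off the alkenyl transfer with loss of boron that tricoordinate alkenylboronates show towards quinone methides. C2 and C3 are fixed relative to each other by suprafacial addition to the E alkene (2,3-trans), and their absolute sense, written 2S,3S here because boron ranks below carbon but identical in space with 2R,3S of the target, by the two 3,3'-aryl walls of the catalyst, which expose one face of bound 14 to one orientation of 10. Slow addition keeps 14 dilute so that the alkene competes with the nucleophilic C6 and C8 positions of ring A, the weak acid spares the MOM groups, the geranyl alkenes and the C2–O1 bond of 15, and the crystalline MIDA boronate can be recrystallised to raise enantiopurity.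

Step 8
Reactants: 15 (2S,3S)-chroman-3-yl MIDA boronate
Product: 17 (2R,3S)-2-[3-geranyl-4,5-bis(methoxymethoxy)phenyl]-5,7-bis(methoxymethoxy)chroman-3-ol, via boronic acid 16 (not isolated)
Conditions: 1 M aq NaOH (3 equiv), THF, 0 °C; then 30% H2O2, 0 °C to rt
Reagents that add atoms: hydrogen peroxide, OO (the C3 oxygen); sodium hydroxide, [Na+].[OH-] (the two boron-bound oxygens of 16 only)
Why: Base hydrolysis of the MIDA cage followed by boronate oxidation, in which hydroperoxide adds to the boron of 16 and C3 migrates from boron to oxygen with retention, so the trans relation is kept (the C2 descriptor changes from S to R by rank only) and MOM ethers and unactivated alkenes are inert to basic peroxide.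

Step 9
Reactants: 17 (2R,3S)-tetra-MOM chroman-3-ol
Product: 18 (2R,3S)-2-[3-geranyl-4,5-dihydroxyphenyl]chroman-3,5,7-triol (target, CID44420736)
Conditions: 1.25 M HCl in MeOH, THF, 35 °C, argon
Reagents that add atoms: none
Why: Acid-catalysed acetal exchange with methanol, the usual unmasking of MOM-protected C-prenylated and C-geranylated flavonoids, removes all four MOM groups as dimethoxymethane without touching C2, C3 or the E alkene.

Compound list
1 | 3,5-dibromo-2-hydroxybenzaldehyde (3,5-dibromosalicylaldehyde) | O=Cc1cc(Br)cc(Br)c1O | starting material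
2 | 3,5-dibromo-2-hydroxyphenyl formate | O=COc1cc(Br)cc(Br)c1O | intermediate
3 | 3,5-dibromobenzene-1,2-diol (3,5-dibromocatechol) | Oc1cc(Br)cc(Br)c1O | intermediate
4 | 1,5-dibromo-2,3-bis(methoxymethoxy)benzene | COCOc1cc(Br)cc(Br)c1OCOC | intermediate
5 | geranyl bromide, (2E)-1-bromo-3,7-dimethylocta-2,6-diene | CC(C)=CCC/C(C)=C/CBr | starting material
6 | [5-bromo-2,3-bis(methoxymethoxy)phenyl]lithium | [Li]c1cc(Br)cc(OCOC)c1OCOC | intermediate
7 | [5-bromo-2,3-bis(methoxymethoxy)phenyl]copper | [Cu]c1cc(Br)cc(OCOC)c1OCOC | intermediate
8 | 5-bromo-1-[(2E)-3,7-dimethylocta-2,6-dienyl]-2,3-bis(methoxymethoxy)benzene | CC(C)=CCC/C(C)=C/Cc1cc(Br)cc(OCOC)c1OCOC | intermediate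
9 | vinylboronic acid MIDA ester (vinyl MIDA boronate) | C=C[B-]12OC(=O)C[N+]1(C)CC(=O)O2 | starting material
10 | (E)-2-[3-geranyl-4,5-bis(methoxymethoxy)phenyl]vinyl MIDA boronate | CC(C)=CCC/C(C)=C/Cc1cc(/C=C/[B-]23OC(=O)C[N+]2(C)CC(=O)O3)cc(OCOC)c1OCOC | intermediate
11 | 2,4,6-trihydroxybenzaldehyde | O=Cc1c(O)cc(O)cc1O | starting material
12 | 2-hydroxy-4,6-bis(methoxymethoxy)benzaldehyde | O=Cc1c(O)cc(OCOC)cc1OCOC | intermediate
13 | 2-(hydroxymethyl)-3,5-bis(methoxymethoxy)phenol | OCc1c(O)cc(OCOC)cc1OCOC | intermediate
14 | 3,5-bis(methoxymethoxy)-6-methylidenecyclohexa-2,4-dien-1-one (ortho-quinone methide) | C=C1C(=O)C=C(OCOC)C=C1OCOC | intermediate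
15 | (2S,3S)-2-[3-geranyl-4,5-bis(methoxymethoxy)phenyl]-5,7-bis(methoxymethoxy)chroman-3-yl MIDA boronate, 2,3-trans | CC(C)=CCC/C(C)=C/Cc1cc([C@H]2Oc3cc(OCOC)cc(OCOC)c3C[C@@H]2[B-]45OC(=O)C[N+]4(C)CC(=O)O5)cc(OCOC)c1OCOC | intermediate
16 | (2S,3S)-2-[3-geranyl-4,5-bis(methoxymethoxy)phenyl]-5,7-bis(methoxymethoxy)chroman-3-ylboronic acid | CC(C)=CCC/C(C)=C/Cc1cc([C@H]2Oc3cc(OCOC)cc(OCOC)c3C[C@@H]2B(O)O)cc(OCOC)c1OCOC | intermediate
17 | (2R,3S)-2-[3-geranyl-4,5-bis(methoxymethoxy)phenyl]-5,7-bis(methoxymethoxy)chroman-3-ol | CC(C)=CCC/C(C)=C/Cc1cc([C@H]2Oc3cc(OCOC)cc(OCOC)c3C[C@@H]2O)cc(OCOC)c1OCOC | intermediate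
18 | (2R,3S)-2-[3-geranyl-4,5-dihydroxyphenyl]chroman-3,5,7-triol | CC(C)=CCC/C(C)=C/Cc1cc([C@H]2Oc3cc(O)cc(O)c3C[C@@H]2O)cc(O)c1O | target

Total step count: 9. Longest linear sequence: 7 (steps 1, 2, 3, 4, 7, 8, 9).

Steps most likely to fail

Step 7. Three things may go wrong.
- The bulk of the boryl cage at the attacking carbon may slow the cycloaddition. Self-condensation of the quinone methide, through attack by ring A carbons or the geranyl alkenes, could then take over.
- The C2–O1 bond of the product lies antiperiplanar to C3–B. It may ionise under acid, with ring opening and loss of boron.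
- Facial selectivity may be poor, because the catalyst holds only the heterodiene.

The fallback uses known chemistry, sets out from 10 and 12 and comes back at 17. Aqueous NaOH in THF frees the (E)-styrylboronic acid F1. Heating it with salicylaldehyde 12 and a substoichiometric amount of dibenzylamine in dioxane at 90 °C gives the racemic 2-aryl-2H-chromene F2, by catalytic Petasis borono-Mannich condensation, loss of the amine and oxa-6π electrocyclisation. Next comes copper-catalysed enantioselective protoboration under kinetic resolution (CuCl, (R,R)-Ph-BPE, NaOt-Bu, B2pin2, MeOH, THF). This reaction is known for 2-aryl-2H-chromenes and does not touch unactivated trisubstituted alkenes. It places boron on C3, anti to the C2 aryl group of the faster-reacting enantiomer, and gives the (2S,3S)-3-(pinacolatoboryl)flavan F3, at the price of half the material. NaBO3·4H2O in THF/H2O then oxidises it with retention to 17.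

Step 9. The freed 4'-phenol may add under acid to the neighbouring geranyl alkene, closing a chroman. The released formaldehyde equivalent may also be captured by the very nucleophilic ring A.

The fallback sets out from 17 and comes back at 18. TESOTf and 2,2'-bipyridyl in CH2Cl2 at 0 °C exchange the four aryl MOM ethers for silyl ethers and silylate the C3 hydroxyl, giving the pentakis(triethylsilyl) ether F4. The one-carbon unit leaves in the aqueous wash as a pyridinium salt before any phenol is free. Et3N·3HF in THF at 0 °C under argon then frees all five hydroxyls without Brønsted acid catalysis.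

Step 4. Oxidative addition to the electron-rich aryl bromide may be slow. Palladium hydride may shift the geranyl double bonds, and the MIDA ligand may be partly lost at raised temperature.

The fallback sets out from 8 and comes back at 10. Bromine–lithium exchange (n-BuLi, THF, −78 °C) and quenching with DMF give the aldehyde F5. Boron-Wittig olefination with CH2(Bpin)2 and lithium 2,2,6,6-tetramethylpiperidide (THF, 0 °C) gives the (E)-alkenyl pinacol boronate F6. Heating this with N-methyliminodiacetic acid and HC(OEt)3 in DMSO at 100 °C exchanges pinacol for the MIDA ligand and gives 10.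

Further compounds
F1 | step 7 | (E)-2-[3-geranyl-4,5-bis(methoxymethoxy)phenyl]vinylboronic acid | CC(C)=CCC/C(C)=C/Cc1cc(/C=C/B(O)O)cc(OCOC)c1OCOC
F2 | step 7 | racemic 2-[3-geranyl-4,5-bis(methoxymethoxy)phenyl]-5,7-bis(methoxymethoxy)-2H-chromene | CC(C)=CCC/C(C)=C/Cc1cc(C2C=Cc3c(OCOC)cc(OCOC)cc3O2)cc(OCOC)c1OCOC
F3 | step 7 | (2S,3S)-2-[3-geranyl-4,5-bis(methoxymethoxy)phenyl]-5,7-bis(methoxymethoxy)-3-(4,4,5,5-tetramethyl-1,3,2-dioxaborolan-2-yl)chroman | CC(C)=CCC/C(C)=C/Cc1cc([C@H]2Oc3cc(OCOC)cc(OCOC)c3C[C@@H]2B4OC(C)(C)C(C)(C)O4)cc(OCOC)c1OCOC
F4 | step 9 | (2R,3S)-pentakis(triethylsilyl) ether of 18 | CC(C)=CCC/C(C)=C/Cc1cc([C@H]2Oc3cc(O[Si](CC)(CC)CC)cc(O[Si](CC)(CC)CC)c3C[C@@H]2O[Si](CC)(CC)CC)cc(O[Si](CC)(CC)CC)c1O[Si](CC)(CC)CC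
F5 | step 4 | 3-geranyl-4,5-bis(methoxymethoxy)benzaldehyde | CC(C)=CCC/C(C)=C/Cc1cc(C=O)cc(OCOC)c1OCOC
F6 | step 4 | (E)-2-[3-geranyl-4,5-bis(methoxymethoxy)phenyl]vinylboronic acid pinacol ester | CC(C)=CCC/C(C)=C/Cc1cc(/C=C/B2OC(C)(C)C(C)(C)O2)cc(OCOC)c1OCOC
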